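**Direct plan (conditional)**

A direct plan would join two pre-functionalised halves by a crossed Claisen condensation. The chromene methyl ketone A1 (from C-prenylation of 2,4-dihydroxyacetophenone and oxidative cyclisation) would be acylated as its dianion by the silyl-protected prenylbenzoate A2 to give the silylated diketone A3, and fluoride would free the phenol. Its weakest steps would be:
- the Friedel–Crafts C-prenylation of the resorcinol ketone, which would give C3/C5-, bis- and O-alkylated by-products at low conversion;
- the ortho-C-prenylation of the 4-hydroxybenzoate phenoxide, where O-alkylation and dialkylation would compete;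
- the silylation/desilylation pair, two steps that would add no skeletal complexity.

**New strategy**

The route would rest on the fact that in both rings the C5 unit sits on the carbon ortho to a phenolic oxygen (A ring: C4a beside O1–C8a of the 2H-pyran; B ring: C3' beside C4'–OH), so each is the [3,3] image of an O-bound tertiary C5 ether. A diaryl ester carrying a 1,1-dimethylpropargyl ether on the A ring and a 1,1-dimethylallyl ether on the B ring would, in one thermal operation, close the pyran ring and set the prenyl group. The B-ring aroyl unit, parked on the A-ring ortho oxygen, would switch off the chelate that directs angular closure; it would be moved to carbon last. C-Prenylations with electrophiles and protecting groups disappear.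

Key step: step 5

Remark: the target is achiral (no stereogenic centre; the chromene alkene is ring-locked and the prenyl alkene carries two identical methyls), so no stereocontrol is required.

**Route**

Step 1
Reactants: 1, 2,4-dihydroxyacetophenone; 2, 3-chloro-3-methylbut-1-yne
Product: 3, 1-[2-hydroxy-4-(2-methylbut-3-yn-2-yloxy)phenyl]ethanone
Conditions: K2CO3 (1.5 equiv), KI (cat.), CuI (cat.), acetone, reflux
Reagents that add atoms: 3-chloro-3-methylbut-1-yne (2), C#CC(C)(C)Cl
Why: Copper-assisted O-propargylation (Williamson-type etherification with a tertiary propargylic chloride) should occur only at the more acidic, unchelated 4-OH, because the 2-OH is held in the hydrogen bond to the acetyl carbonyl.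

Step 2
Reactants: 4, 4-fluorobenzaldehyde; 5, 2-methylbut-3-en-2-ol
Product: 6, 4-(2-methylbut-3-en-2-yloxy)benzaldehyde
Conditions: 5, NaH (1.2 equiv), THF, 0 °C; then 4, DMF, 0 °C → rt
Reagents that add atoms: 2-methylbut-3-en-2-ol (5), CC(C)(O)C=C
Why: Nucleophilic aromatic substitution (SNAr) of the para-formyl-activated fluoride by the tertiary allylic alkoxide, the reaction type used to make 4-tert-alkoxybenzaldehydes, places the reverse-prenyl group on oxygen with no O/C ambiguity; a tertiary alkoxide has no α-hydrogen and cannot reduce the aldehyde.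

Step 3
Reactants: 6
Product: 7, 4-(2-methylbut-3-en-2-yloxy)benzoic acid
Conditions: NaClO2, NaH2PO4, 2-methyl-2-butene (excess), t-BuOH/H2O, rt
Reagents that add atoms: sodium chlorite, [Na+].[O-]Cl=O
Why: Pinnick oxidation is selective for the aldehyde, and the excess trisubstituted alkene scavenges HOCl faster than the terminal vinyl group of the ether can react.

Step 4
Reactants: 3; 7
Product: 8, 2-acetyl-5-(2-methylbut-3-yn-2-yloxy)phenyl 4-(2-methylbut-3-en-2-yloxy)benzoate
Conditions: EDC·HCl (1.3 equiv), DMAP (0.3 equiv), CH2Cl2, 0 °C → rt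
Reagents that add atoms: none
Why: Steglich esterification, with DMAP acyl transfer overcoming the hydrogen-bonded ortho-acetyl phenol, should give the ester under neutral conditions that leave both tertiary ethers intact.

Step 5
Reactants: 8
Product: 11 6-acetyl-2,2-dimethyl-2H-chromen-7-yl 4-hydroxy-3-(3-methylbut-2-enyl)benzoate, via 2-acetyl-5-(2-methylbut-3-yn-2-yloxy)phenyl 4-hydroxy-3-(3-methylbut-2-enyl)benzoate 9 (not isolated), via 2-acetyl-5-hydroxy-4-(3-methylbuta-1,2-dienyl)phenyl 4-hydroxy-3-(3-methylbut-2-enyl)benzoate 10 (not isolated)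
Conditions: N,N-diethylaniline (degassed, 0.05 M), 180 °C, 2–4 h, Ar
Reagents that add atoms: none
Why: On the B ring the aryl 1,1-dimethylallyl ether should undergo a concerted [3,3] shift to the free ortho carbon (C3' and C5' are equivalent, para is blocked) and re-aromatise to prenylphenol 9. On the A ring the aryl 1,1-dimethylpropargyl ether should undergo a [3,3] shift to an ortho-allenyl dienone that enolises to allenylphenol 10; a 1,5-hydrogen shift then gives the o-quinone methide, and a thermal 6π oxa-electrocyclisation closes the 2H-pyran ring (C4–C4a made by the sigmatropic step, O1–C2 by the electrocyclisation). Both are long-known reaction types (aromatic Claisen rearrangement of tertiary allyl aryl ethers; thermal aryl propargyl ether to 2H-chromene rearrangement), run here in one flask because they share a temperature window, in whichever order they occur. No stereocentre is formed. The step needs the A-ring shift to go to C4 of the ester-bearing ring (para to the ester oxygen) and not to C6 between the two oxygens: a free ortho-hydroxy ketone would go to the flanked carbon because its OH···O=C chelate fixes the ring double bond on that side, but in 8 that oxygen carries the aroyl group, so the chelate is absent and the flanked carbon is screened, which should reproduce the para preference of meta-alkoxy and meta-acyloxy aryl propargyl ethers. The amine solvent keeps the medium non-acidic, so the new prenylphenol should not close to a chroman.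

Step 6
Reactants: 11
Product: 12, glyinflanin C, 1-(7-hydroxy-2,2-dimethyl-2H-chromen-6-yl)-3-[4-hydroxy-3-(3-methylbut-2-enyl)phenyl]propane-1,3-dione
Conditions: LiHMDS (3.5 equiv), THF, −20 °C → rt; AcOH, then aq. NH4Cl (pH about 5)
Reagents that add atoms: none
Why: Baker–Venkataraman rearrangement: the methyl ketone enolate attacks the neighbouring aryl ester through a six-membered transition state and the aroyl group moves from O to C, driven by formation of the diketonate (base is consumed by the B-ring phenol, the enolate and the diketone); the mildly acidic quench avoids cyclodehydration to the flavone.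

**Compound list**

1 | 2,4-dihydroxyacetophenone | CC(=O)c1ccc(O)cc1O | starting material
2 | 3-chloro-3-methylbut-1-yne | C#CC(C)(C)Cl | starting material
3 | 1-[2-hydroxy-4-(2-methylbut-3-yn-2-yloxy)phenyl]ethanone | CC(=O)c1ccc(OC(C)(C)C#C)cc1O | intermediate
4 | 4-fluorobenzaldehyde | O=Cc1ccc(F)cc1 | starting material
5 | 2-methylbut-3-en-2-ol | CC(C)(O)C=C | starting material
6 | 4-(2-methylbut-3-en-2-yloxy)benzaldehyde | O=Cc1ccc(OC(C)(C)C=C)cc1 | intermediate
7 | 4-(2-methylbut-3-en-2-yloxy)benzoic acid | OC(=O)c1ccc(OC(C)(C)C=C)cc1 | intermediate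
8 | 2-acetyl-5-(2-methylbut-3-yn-2-yloxy)phenyl 4-(2-methylbut-3-en-2-yloxy)benzoate | CC(=O)c1ccc(OC(C)(C)C#C)cc1OC(=O)c1ccc(OC(C)(C)C=C)cc1 | intermediate
9 | 2-acetyl-5-(2-methylbut-3-yn-2-yloxy)phenyl 4-hydroxy-3-(3-methylbut-2-enyl)benzoate | CC(=O)c1ccc(OC(C)(C)C#C)cc1OC(=O)c1ccc(O)c(CC=C(C)C)c1 | intermediate
10 | 2-acetyl-5-hydroxy-4-(3-methylbuta-1,2-dienyl)phenyl 4-hydroxy-3-(3-methylbut-2-enyl)benzoate | CC(=O)c1cc(C=C=C(C)C)c(O)cc1OC(=O)c1ccc(O)c(CC=C(C)C)c1 | intermediate
11 | 6-acetyl-2,2-dimethyl-2H-chromen-7-yl 4-hydroxy-3-(3-methylbut-2-enyl)benzoate | CC(=O)c1cc2C=CC(C)(C)Oc2cc1OC(=O)c1ccc(O)c(CC=C(C)C)c1 | intermediate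
12 | glyinflanin C | CC(C)=CCc1cc(C(=O)CC(=O)c2cc3c(cc2O)OC(C)(C)C=C3)ccc1O | target

**Step count and risks**

Total steps: 6. Longest linear sequence: 5 (steps 2, 3, 4, 5, 6).

Steps most likely to fail:

1. Step 5. The propargyl unit may migrate to the carbon between the two oxygens, so that the angular pyran closes in competition with the linear one, and the tertiary allyl group may be lost by ionisation at high temperature. The fallback would block the flanked carbon and sets out from 1. Iodination (I2, HIO3, aq. EtOH) should give 2,4-dihydroxy-3-iodoacetophenone F1. Etherification with 2 as in step 1 should give 1-[2-hydroxy-3-iodo-4-(2-methylbut-3-yn-2-yloxy)phenyl]ethanone F2. Esterification with 7 as in step 4 should give 2-acetyl-6-iodo-5-(2-methylbut-3-yn-2-yloxy)phenyl 4-(2-methylbut-3-en-2-yloxy)benzoate F3. The same thermal cascade, now with only one free ortho carbon on the A ring, should give 6-acetyl-8-iodo-2,2-dimethyl-2H-chromen-7-yl 4-hydroxy-3-(3-methylbut-2-enyl)benzoate F4. Palladium-catalysed hydrodeiodination (Pd(PPh3)4, HCO2Na, DMF, 80 °C) would then return to the route at 11.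

2. Step 6. The B-ring phenoxide, formed first, may deactivate the aroyl carbonyl so that acyl transfer is slow and ester cleavage takes over. The fallback sets out from 11. Silylation (TBSCl, imidazole, DMF) should give 6-acetyl-2,2-dimethyl-2H-chromen-7-yl 4-(tert-butyldimethylsilyloxy)-3-(3-methylbut-2-enyl)benzoate F5. Baker–Venkataraman rearrangement of this non-phenoxide ester (LiHMDS, THF, −78 °C → rt) should give 1-(7-hydroxy-2,2-dimethyl-2H-chromen-6-yl)-3-[4-(tert-butyldimethylsilyloxy)-3-(3-methylbut-2-enyl)phenyl]propane-1,3-dione F6. Buffered fluoride (TBAF, AcOH, THF, 0 °C) would return to the route at 12.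

3. Step 2. Substitution by the hindered tertiary alkoxide may be sluggish, with the aldehyde consumed by reversible addition and side reactions. The fallback sets out from 2. Commercial 4-hydroxybenzaldehyde F7 would be O-alkylated with 2 (K2CO3, KI, CuI, acetone, reflux) to 4-(2-methylbut-3-yn-2-yloxy)benzaldehyde F8. Lindlar semi-hydrogenation (H2, Pd/CaCO3–Pb, quinoline, EtOAc) would return to the route at 6.

**Further compounds**

F1 | step 5 | 1-(2,4-dihydroxy-3-iodophenyl)ethanone | CC(=O)c1ccc(O)c(I)c1O
F2 | step 5 | 1-[2-hydroxy-3-iodo-4-(2-methylbut-3-yn-2-yloxy)phenyl]ethanone | CC(=O)c1ccc(OC(C)(C)C#C)c(I)c1O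
F3 | step 5 | 2-acetyl-6-iodo-5-(2-methylbut-3-yn-2-yloxy)phenyl 4-(2-methylbut-3-en-2-yloxy)benzoate | CC(=O)c1ccc(OC(C)(C)C#C)c(I)c1OC(=O)c1ccc(OC(C)(C)C=C)cc1
F4 | step 5 | 6-acetyl-8-iodo-2,2-dimethyl-2H-chromen-7-yl 4-hydroxy-3-(3-methylbut-2-enyl)benzoate | CC(=O)c1cc2C=CC(C)(C)Oc2c(I)c1OC(=O)c1ccc(O)c(CC=C(C)C)c1
F5 | step 6 | 6-acetyl-2,2-dimethyl-2H-chromen-7-yl 4-(tert-butyldimethylsilyloxy)-3-(3-methylbut-2-enyl)benzoate | CC(=O)c1cc2C=CC(C)(C)Oc2cc1OC(=O)c1ccc(O[Si](C)(C)C(C)(C)C)c(CC=C(C)C)c1
F6 | step 6 | 1-(7-hydroxy-2,2-dimethyl-2H-chromen-6-yl)-3-[4-(tert-butyldimethylsilyloxy)-3-(3-methylbut-2-enyl)phenyl]propane-1,3-dione | CC(C)=CCc1cc(C(=O)CC(=O)c2cc3c(cc2O)OC(C)(C)C=C3)ccc1O[Si](C)(C)C(C)(C)C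
F7 | step 2 | 4-hydroxybenzaldehyde | O=Cc1ccc(O)cc1
F8 | step 2 | 4-(2-methylbut-3-yn-2-yloxy)benzaldehyde | O=Cc1ccc(OC(C)(C)C#C)cc1
A1 | direct plan | 1-(7-hydroxy-2,2-dimethyl-2H-chromen-6-yl)ethanone | CC(=O)c1cc2C=CC(C)(C)Oc2cc1O
A2 | direct plan | methyl 3-(3-methylbut-2-enyl)-4-(triisopropylsilyloxy)benzoate | COC(=O)c1ccc(O[Si](C(C)C)(C(C)C)C(C)C)c(CC=C(C)C)c1
A3 | direct plan | 1-(7-hydroxy-2,2-dimethyl-2H-chromen-6-yl)-3-[3-(3-methylbut-2-enyl)-4-(triisopropylsilyloxy)phenyl]propane-1,3-dione | CC(C)=CCc1cc(C(=O)CC(=O)c2cc3c(cc2O)OC(C)(C)C=C3)ccc1O[Si](C(C)C)(C(C)C)C(C)C
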